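**Assumption:** only reactants, intermediates and products are numbered; bases, catalysts and solvents appear in the conditions. The target's cyclopropanes are (1R,3S), the series opposite to (+)-2-carene, so (S)-carvone is the chiral source.

## Retrosynthetic overview

1. Target 14 is the syn-[4+4] "dimer" of two 1,5-H tautomers of one cyclopentadiene; retro-Cope (boat) gives the cis-syn-cis head-to-head cyclobutane 13, and retro-[2+2] gives dienes 11 + 12.
2. 11 and 12 both come from one acyclic dienyl carbinol 10 by cationic 4π-electrocyclisation; carbinol → two cyclopentadienes → cyclobutane → tricycle is run in one flask.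
3. 10 comes from enol lactone 6 plus isopropenyl and vinyl Grignard reagents; opening the lactone masks the side-chain ketone as its enolate.
4. 6 comes from Baeyer–Villiger oxidation of ent-car-3-en-2-one 4, made from (S)-carvone 1 by 1,3-elimination, which sets all four cyclopropane stereocentres.
5. Ring order: cyclopropanes (step 1) → two cyclopentadienes and the cyclobutane → bridged tricyclo[4.2.1.1(2,5)]decadiene core (step 4).

## Route

**Step 1**
Reactants: 1 (S)-(+)-carvone; 2 hydrogen chloride
Product: 4 (1R,6S)-3,7,7-trimethylbicyclo[4.1.0]hept-3-en-2-one, via tertiary chloride 3 (not isolated)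
Conditions: HCl (g, 1.05 equiv), Et2O, −10 °C; then t-BuOK (1.2 equiv), THF, 0 °C, one pot
Reagents that add atoms: none
Why: Markovnikov hydrochlorination of the isopropenyl group, then kinetic α'-enolate formation and 3-exo-tet intramolecular alkylation (1,3-elimination) close the cis-fused gem-dimethylcyclopropane; C5 of carvone becomes C6 and the cis fusion forces C1, so both cyclopropane centres of each half of the target are fixed here.

**Step 2**
Reactants: 4 (1R,6S)-3,7,7-trimethylbicyclo[4.1.0]hept-3-en-2-one; 5 3-chloroperoxybenzoic acid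
Product: 6 (1R,7S)-4,8,8-trimethyl-3-oxabicyclo[5.1.0]oct-4-en-2-one
Conditions: mCPBA (1.1 equiv), CH2Cl2, 0 °C to rt
Reagents that add atoms: 3-chloroperoxybenzoic acid, OOC(=O)c1cccc(Cl)c1
Why: Baeyer–Villiger oxidation in which the α-methylalkenyl group migrates in preference to the poorly migrating cyclopropyl group, giving the seven-membered enol lactone; no stereocentre is touched.

**Step 3**
Reactants: 6 (1R,7S)-4,8,8-trimethyl-3-oxabicyclo[5.1.0]oct-4-en-2-one; 7 isopropenylmagnesium bromide; 8 vinylmagnesium bromide
Product: 10 4-[(1S,3R)-3-(3-hydroxy-2-methylpenta-1,4-dien-3-yl)-2,2-dimethylcyclopropyl]butan-2-one (carbinol epimers), via magnesium enolate 9 (not isolated)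
Conditions: isopropenylMgBr (1.05 equiv), THF, −78 °C; then LaCl3·2LiCl (0.3 equiv), vinylMgBr (1.5 equiv), −78 to 0 °C; aq. NH4Cl
Reagents that add atoms: isopropenylmagnesium bromide, CC(=C)[Mg]Br; vinylmagnesium bromide, C=C[Mg]Br
Why: Grignard cleavage of the enol ester (acyl substitution) releases the side-chain ketone as its magnesium enolate, which protects it while the second Grignard reagent adds 1,2 to the new hindered cyclopropyl isopropenyl ketone; the new carbinol centre forms as a mixture and is destroyed in step 4.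

**Step 4**
Reactants: 10 4-[(1S,3R)-3-(3-hydroxy-2-methylpenta-1,4-dien-3-yl)-2,2-dimethylcyclopropyl]butan-2-one (two molecules)
Product: 14 (1S,2S,5S,6S)-1,3-dimethyl-4,8-bis[(1R,3S)-2,2-dimethyl-3-(3-oxobutyl)cyclopropyl]tricyclo[4.2.1.1(2,5)]deca-3,7-diene, via 5-methyl diene 11 (not isolated), via 2-methyl diene 12 (not isolated), via cyclobutane dimer 13 (not isolated)
Conditions: TsOH·H2O (5 mol %), 4 Å MS, PhCl (0.5 M), −20 °C; K2CO3 (10 mol %); [Ir(dF(CF3)ppy)2(dtbbpy)]PF6 (1 mol %), 450 nm, degassed, −40 °C; then 70 °C, dark; preparative HPLC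
Reagents that add atoms: none
Why: Proposed new method: acid ionisation of the bis-allylic carbinol gives a 3-cyclopropylpentadienyl cation that closes by Nazarov-type conrotatory 4π-electrocyclisation and loses a proton to exactly the two kinetic tautomers 11 and 12 (no 1,5-H scrambling in the cold); triplet energy transfer (sensitiser ET about 61 kcal/mol, above the dienes but below isolated alkenes, vinylcyclopropanes and ketones, so products and cyclopropanes are not excited) then joins the unsubstituted C4=C5 of 12 to the cyclopropyl-bearing C1=C2 of 11 through a bis-allyl diradical to the stacked cis-syn-cis head-to-head cyclobutane 13, whose cis-1,2-dialkenylcyclobutane unit undergoes boat Cope [3,3] rearrangement on warming and carries the face-to-face geometry into the four core stereocentres (syn, all S); their sense relative to the cyclopropanes rests only on weak substrate bias, so 14 is one of up to four syn facial isomers, beside [4+2] and anti-[2+2] dimers, and is separated; closest known reactions are the acid-mediated cyclisation of 1,4-dien-3-ols to cyclopentadienes, the sensitised photodimerisation of cyclopentadiene and isoprene, and the cis-1,2-divinylcyclobutane to cycloocta-1,5-diene Cope rearrangement.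

## Compound list

1 | (S)-(+)-carvone, (5S)-2-methyl-5-(prop-1-en-2-yl)cyclohex-2-en-1-one | CC1=CC[C@@H](CC1=O)C(C)=C | starting material
2 | hydrogen chloride | Cl | starting material
3 | (5S)-5-(2-chloropropan-2-yl)-2-methylcyclohex-2-en-1-one | CC1=CC[C@@H](CC1=O)C(C)(C)Cl | intermediate
4 | (1R,6S)-3,7,7-trimethylbicyclo[4.1.0]hept-3-en-2-one (ent-car-3-en-2-one, cis-fused) | CC1=CC[C@H]2[C@@H](C1=O)C2(C)C | intermediate
5 | 3-chloroperoxybenzoic acid | OOC(=O)c1cccc(Cl)c1 | starting material
6 | (1R,7S)-4,8,8-trimethyl-3-oxabicyclo[5.1.0]oct-4-en-2-one (enol lactone, cis-fused) | CC1=CC[C@H]2[C@@H](C(=O)O1)C2(C)C | intermediate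
7 | isopropenylmagnesium bromide | CC(=C)[Mg]Br | starting material
8 | vinylmagnesium bromide | C=C[Mg]Br | starting material
9 | bromomagnesium (Z)-enolate of 4-[(1S,3R)-2,2-dimethyl-3-(2-methylprop-2-enoyl)cyclopropyl]butan-2-one | C/C(O[Mg]Br)=C/C[C@H]1[C@@H](C(=O)C(C)=C)C1(C)C | intermediate
10 | 4-[(1S,3R)-3-(3-hydroxy-2-methylpenta-1,4-dien-3-yl)-2,2-dimethylcyclopropyl]butan-2-one (cis-cyclopropane; both carbinol epimers) | CC(=O)CC[C@H]1[C@@H](C(O)(C=C)C(C)=C)C1(C)C | intermediate
11 | 4-[(1S,3R)-2,2-dimethyl-3-(5-methylcyclopenta-1,4-dien-1-yl)cyclopropyl]butan-2-one | CC1=CCC=C1[C@@H]1[C@H](CCC(C)=O)C1(C)C | intermediate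
12 | 4-[(1S,3R)-2,2-dimethyl-3-(2-methylcyclopenta-1,4-dien-1-yl)cyclopropyl]butan-2-one | CC1=C([C@@H]2[C@H](CCC(C)=O)C2(C)C)C=CC1 | intermediate
13 | cis-syn-cis head-to-head [2+2] dimer: 4,10-dimethyl-1,3-bis[(1R,3S)-2,2-dimethyl-3-(3-oxobutyl)cyclopropyl]tricyclo[5.3.0.0(2,6)]deca-3,9-diene; both cyclopentene rings on one face of the cyclobutane; H-2, H-6, H-7 and the C-1 cyclopropyl on the other | CC1=C([C@@H]3[C@H](CCC(C)=O)C3(C)C)[C@@H]2[C@H](C1)[C@@H]1CC=C(C)[C@]21[C@@H]1[C@H](CCC(C)=O)C1(C)C | intermediate
14 | (1S,2S,5S,6S)-1,3-dimethyl-4,8-bis[(1R,3S)-2,2-dimethyl-3-(3-oxobutyl)cyclopropyl]tricyclo[4.2.1.1(2,5)]deca-3,7-diene (syn; CNP0300925.1) | CC(=O)CC[C@H]1[C@@H](C2=C[C@@H]3C[C@@]2(C)[C@H]2C[C@@H]3C([C@@H]3[C@H](CCC(C)=O)C3(C)C)=C2C)C1(C)C | target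

## Step count and risks

Total step count: 4. Longest linear sequence: 4 steps, from 1 to 14.

**Step 4 is the most likely to fail.** Diels–Alder adducts and the anti cyclobutane will compete with 13, acid may open the cyclopropylcarbinyl cation, and nothing pairs the two diene faces. The fallback makes the photodimerisation intramolecular. It sets out from 10: two molecules are condensed with hydrazine hydrate (0.5 equiv, EtOH, rt) to the ketazine of 10 F1. The same acid treatment gives the bis(cyclopentadienyl) ketazine F2, in which the two dienes are held side by side. Sensitised irradiation and warming then give the ansa-ketazine of the target F3. Hydrolysis of the azine (aqueous oxalic acid, THF, rt) comes back to the route at 14.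

**Step 2 is the second risk.** The conjugated ketone oxidises slowly and the enol lactone can be epoxidised by excess peracid. The fallback sets out from 4: conjugate reduction (L-Selectride, THF, −78 °C) gives (1R,6S)-3,7,7-trimethylbicyclo[4.1.0]heptan-2-one F4. Its Baeyer–Villiger oxidation is unambiguous (secondary alkyl migrates) and gives the saturated lactone F5. Isopropenyl and then vinyl Grignard reagents as in step 3 give the diol F6. Dess–Martin oxidation of the secondary alcohol comes back to the route at 10.

**Step 3 is the third risk.** Over-addition of the first Grignard reagent, 1,4-addition of the second, or aldol closure of enolate 9 onto the new ketone would give wrong carbinols. The fallback replaces the two reagents by one [4+1] annulation. It sets out from 6, which is treated with (pent-2-ene-1,4-diyl)magnesium F7, made from (E)-penta-1,3-diene and activated magnesium. Both C–C bonds then come from one reagent and the product is the cyclopentenol F8. Dehydration with catalytic TsOH and 1,5-H equilibration at rt give a tautomer mixture that contains 11 and 12, where it comes back to the route before the irradiation stage of step 4.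

## Further compounds

F1 | step 4 | ketazine of 10, N,N'-bis{4-[(1S,3R)-3-(3-hydroxy-2-methylpenta-1,4-dien-3-yl)-2,2-dimethylcyclopropyl]butan-2-ylidene}hydrazine | CC(CC[C@H]1[C@@H](C(O)(C=C)C(C)=C)C1(C)C)=NN=C(C)CC[C@H]1[C@@H](C(O)(C=C)C(C)=C)C1(C)C
F2 | step 4 | bis(cyclopentadienyl) ketazine (one 2-methyl and one 5-methyl cyclopenta-1,4-dien-1-yl unit) | CC(CC[C@H]1[C@@H](C2=C(C)CC=C2)C1(C)C)=NN=C(C)CC[C@H]1[C@@H](C2=CCC=C2C)C1(C)C
F3 | step 4 | ansa-ketazine of the target (both side-chain C=O of 14 joined as C=N–N=C) | CC(=N9)CC[C@H]1[C@@H](C2=C[C@@H]3C[C@@]2(C)[C@H]2C[C@@H]3C([C@@H]3[C@H](CCC(C)=N9)C3(C)C)=C2C)C1(C)C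
F4 | step 2 | (1R,6S)-3,7,7-trimethylbicyclo[4.1.0]heptan-2-one (C-3 epimers) | CC1CC[C@H]2[C@@H](C1=O)C2(C)C
F5 | step 2 | (1R,7S)-4,8,8-trimethyl-3-oxabicyclo[5.1.0]octan-2-one (C-4 epimers) | CC1CC[C@H]2[C@@H](C(=O)O1)C2(C)C
F6 | step 2 | 4-[(1S,3R)-3-(3-hydroxy-2-methylpenta-1,4-dien-3-yl)-2,2-dimethylcyclopropyl]butan-2-ol | CC(O)CC[C@H]1[C@@H](C(O)(C=C)C(C)=C)C1(C)C
F7 | step 3 | (pent-2-ene-1,4-diyl)magnesium (2-methyl-1-magnesacyclopent-3-ene) | CC1C=CC[Mg]1
F8 | step 3 | 4-[(1S,3R)-3-(1-hydroxy-2-methylcyclopent-3-en-1-yl)-2,2-dimethylcyclopropyl]butan-2-one | CC(=O)CC[C@H]1[C@@H](C2(O)CC=CC2C)C1(C)C
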